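## Retrosynthetic overview

1. The last bond is the central C–C single bond of the (E,E)-diene, made by Suzuki–Miyaura coupling of an (E)-alkenyl iodide (rings A and B with the triene) and an unprotected alkenyl pinacolboronate carrying the carbamate, the free hydroxyl and the 2-methoxyacrylamide.
2. Ring A is numbered O1, C2 (CH2 link to ring B), C3 (CH3), C4 (CH2), C5 (tertiary carbinol), C6 (diene arm). It is traced back to a δ-lactone with C6 as the carbonyl; the C6 arm then comes from alkyllithium addition and axial hydride reduction of the hemiketal (2,6-cis).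
3. Key disconnection: the lactone is cut at C4–C5 and O1–C6 into a trans-2,3-disubstituted oxetane (O1, C2, C3, C4) and the lithium enolate of the (S)-lactic acid/pivalaldehyde dioxolanone (C5, C6). This is a strain-release [4+2] annulation in which the oxetane oxygen is first the leaving group and then the acylating nucleophile.
4. Enabling feature: in ring A, O1–C2–C3–C4 is a 1,3-related oxygen/carbon pair that can be stored as an oxetane, and C5(OH)(CH3)–C6 next to the ring oxygen is a lactic acid skeleton. The tertiary carbinol is therefore bought as (S)-lactate and set by self-regeneration of the stereocentre.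
5. Order of ring formation: ring B first (Prins cyclisation), the temporary oxetane second (anti-crotylboration, ozonolysis/reduction, cyclodehydration), ring A third (key step); the triene and then the diene are built last.

Key step: step 12

Remark: hemiketal 29 is expected as an anomeric mixture in equilibrium with its hydroxy ketone; both converge on the same oxocarbenium ion in step 21, so its anomeric centre is left undefined.

## Route

Step 1
Reactants: 1 methyl (S)-3-hydroxy-2-methylpropanoate
Product: 2 methyl (S)-3-(tert-butyldiphenylsilyloxy)-2-methylpropanoate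
Conditions: TBDPSCl, imidazole, CH2Cl2, 0 to 23 °C
Reagents that add atoms: tert-butyl(chloro)diphenylsilane, CC(C)(C)[Si](Cl)(c1ccccc1)c1ccccc1
Why: Silyl ether formation at the primary hydroxyl should be clean and does not touch the α-stereocentre.

Step 2
Reactants: 2 methyl (S)-3-(tert-butyldiphenylsilyloxy)-2-methylpropanoate
Product: 3 (S)-3-(tert-butyldiphenylsilyloxy)-2-methylpropanal
Conditions: i-Bu2AlH, CH2Cl2, –78 °C; aqueous potassium sodium tartrate
Reagents that add atoms: none
Why: Partial ester reduction with i-Bu2AlH should stop at the aluminium hemiacetal at –78 °C and release the aldehyde on work-up without epimerisation.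

Step 3
Reactants: 3 (S)-3-(tert-butyldiphenylsilyloxy)-2-methylpropanal
Product: 4 (2S,3R)-1-(tert-butyldiphenylsilyloxy)-2-methylhex-5-en-3-ol (hydroxyl anti to methyl)
Conditions: (+)-Ipc2B(allyl), Et2O, –78 °C; then NaOH, H2O2
Reagents that add atoms: (+)-B-allyldiisopinocampheylborane (from (−)-α-pinene), C=CCB([C@H]1C[C@H]2C[C@H](C2(C)C)[C@@H]1C)[C@H]1C[C@H]2C[C@H](C2(C)C)[C@@H]1C
Why: Brown allylboration through a closed chair transition state, in which the (+)-Ipc2B reagent should override the small bias of the α-methyl aldehyde and add to the Re face, setting the 3R carbinol.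

Step 4
Reactants: 4 (2S,3R)-1-(tert-butyldiphenylsilyloxy)-2-methylhex-5-en-3-ol, 5 3-(benzyloxy)propanal
Product: 7 (2R,4S,6R)-2-[2-(benzyloxy)ethyl]-6-[(S)-1-(tert-butyldiphenylsilyloxy)propan-2-yl]tetrahydro-2H-pyran-4-ol (ring B; 2,4,6-all-cis), via ring B trifluoroacetate 6 (not isolated)
Conditions: CF3CO2H, CH2Cl2, 0 to 23 °C; then K2CO3, MeOH
Reagents that add atoms: trifluoroacetic acid (source of the C4 oxygen), OC(=O)C(F)(F)F
Why: Prins cyclisation in which the (E)-oxocarbenium ion closes through a chair with both substituents equatorial and is captured equatorially by trifluoroacetate, so the new C2 and C4 centres should be cis to the existing C6 centre; methanolysis then frees the 4-hydroxyl.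

Step 5
Reactants: 7 ring B alcohol
Product: 8 (2R,4S,6R)-2-[2-(benzyloxy)ethyl]-4-methoxy-6-[(S)-1-(tert-butyldiphenylsilyloxy)propan-2-yl]tetrahydro-2H-pyran
Conditions: NaH, MeI, THF, 0 to 23 °C
Reagents that add atoms: iodomethane, IC
Why: Williamson methylation of the secondary alkoxide with retention at C4.

Step 6
Reactants: 8 ring B methyl ether
Product: 9 2-{(2R,4S,6R)-4-methoxy-6-[(S)-1-(tert-butyldiphenylsilyloxy)propan-2-yl]tetrahydro-2H-pyran-2-yl}ethan-1-ol (its ring is called "the ring B unit of 9" below)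
Conditions: H2 (1 atm), Pd/C, EtOAc, 23 °C
Reagents that add atoms: none
Why: Hydrogenolysis of the benzyl ether, to which the silyl and methyl ethers are inert.

Step 7
Reactants: 9 ring B ethanol
Product: 10 2-(ring B unit of 9)acetaldehyde (CH2CHO at C2 of the all-cis ring)
Conditions: Dess–Martin periodinane, NaHCO3, CH2Cl2, 0 to 23 °C
Reagents that add atoms: none
Why: Buffered Dess–Martin oxidation of a primary alcohol should give the β-alkoxy aldehyde without β-elimination.

Step 8
Reactants: 10 ring B acetaldehyde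
Product: 11 (2R,3S)-3-methyl-1-(ring B unit of 9)pent-4-en-2-ol (hydroxyl anti to methyl)
Conditions: trans-2-butene, KOt-Bu, n-BuLi, THF, –78 to –45 °C; (−)-Ipc2BOMe; BF3·OEt2, –78 °C; then 10; NaOH, H2O2
Reagents that add atoms: trans-2-butene, C/C=C/C (delivered as (−)-B-[(E)-but-2-enyl]diisopinocampheylborane made in the flask)
Why: Brown (E)-crotylboration, whose chair transition state should give the anti adduct while the (−)-Ipc2B ligands direct attack to the Si face (R carbinol, S methyl-bearing carbon).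

Step 9
Reactants: 11 anti homoallylic alcohol
Product: 12 (2S,3R)-2-methyl-4-(ring B unit of 9)butane-1,3-diol
Conditions: O3, CH2Cl2/MeOH, –78 °C; then NaBH4, –78 to 0 °C
Reagents that add atoms: ozone, [O-][O+]=O
Why: Ozonolysis with reductive work-up turns the vinyl group into CH2OH without touching a stereocentre.

Step 10
Reactants: 12 anti 1,3-diol
Product: 14 (2R,3S)-3-methyl-2-[(ring B unit of 9)methyl]oxetane (trans), via primary monotosylate 13 (not isolated)
Conditions: n-BuLi (1 equiv), THF, 0 °C; TsCl; n-BuLi (1 equiv), 0 to 60 °C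
Reagents that add atoms: none
Why: One-flask selective sulfonylation of the primary alkoxide followed by 4-exo-tet Williamson closure by the secondary alkoxide; substitution takes place at the CH2 carbon, so both stereocentres are retained.

Step 11
Reactants: 15 (S)-lactic acid
Product: 16 (2S,5S)-2-tert-butyl-5-methyl-1,3-dioxolan-4-one (cis)
Conditions: t-BuCHO, p-TsOH (cat.), pentane, reflux (water separator); low-temperature crystallisation
Reagents that add atoms: pivalaldehyde, CC(C)(C)C=O
Why: Acid-catalysed acetalisation (Seebach dioxolanone) should favour the cis isomer, which is purified by crystallisation.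

Step 12
Reactants: 14 trans-oxetane, 16 (2S,5S)-2-tert-butyl-5-methyl-1,3-dioxolan-4-one
Product: 19 (3R,5S,6R)-3-hydroxy-3,5-dimethyl-6-[(ring B unit of 9)methyl]tetrahydro-2H-pyran-2-one (ring A lactone), via lithium enolate 17 (not isolated), via ring-opened dioxolanone adduct 18 (not isolated)
Conditions: LiN(i-Pr)2, THF, –78 °C; then 14, BF3·OEt2, –78 to 23 °C
Reagents that add atoms: none
Why: Proposed new method: LiN(i-Pr)2 converts 16 into enolate 17, whose C5 opens the BF3-activated oxetane by SN2 attack at the unsubstituted ring CH2 (C4 of ring A) with release of the four-ring strain, forming C4–C5; the liberated C2–O1 alkoxide then adds to the acylal carbonyl (C6) on warming in the Lewis acidic medium, and collapse of the tetrahedral intermediate expels pivalaldehyde and unveils the tertiary hydroxyl. The closest known reactions are the BF3·OEt2-mediated opening of oxetanes by lithium ester enolates to δ-hydroxy esters and δ-lactones, and the alkylation of this dioxolanone enolate with alkyl halides. Ring A closes as a six-membered lactone by 6-exo-trig acyl substitution (O1 onto C6). The one new stereocentre, C5, is controlled by the tert-butyl-bearing acetal carbon: the electrophile enters anti to tert-butyl, so the oxetane CH2 takes the place of the lactate hydrogen with retention (3R in the lactone). The step needs C- over O-alkylation and attack at CH2 rather than at the substituted oxetane carbon; the soft carbon terminus of the enolate and the primary-versus-secondary difference of the two ring carbons should secure both, and C2 and C3 of ring A are not touched.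

Step 13
Reactants: 19 ring A lactone
Product: 20 3-O-triethylsilyl ether of 19
Conditions: TESOTf, 2,6-lutidine, CH2Cl2, –78 to 0 °C
Reagents that add atoms: triethylsilyl trifluoromethanesulfonate, CC[Si](CC)(CC)OS(=O)(=O)C(F)(F)F
Why: Silyl triflate silylation should cap the hindered tertiary hydroxyl so that it does not quench the alkyllithium of step 20.

Step 14
Reactants: 21 methyl (R)-3-hydroxy-2-methylpropanoate
Product: 22 methyl (R)-3-(tert-butyldimethylsilyloxy)-2-methylpropanoate
Conditions: TBSCl, imidazole, CH2Cl2, 23 °C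
Reagents that add atoms: tert-butyl(chloro)dimethylsilane, CC(C)(C)[Si](C)(C)Cl
Why: Routine silyl ether formation at the primary hydroxyl.

Step 15
Reactants: 22 TBS-protected (R)-ester
Product: 23 (R)-3-(tert-butyldimethylsilyloxy)-2-methylpropanal
Conditions: i-Bu2AlH, CH2Cl2, –78 °C; aqueous potassium sodium tartrate
Reagents that add atoms: none
Why: Low-temperature partial reduction of the ester to the aldehyde, as in step 2.

Step 16
Reactants: 23 (R)-aldehyde
Product: 24 (S)-tert-butyldimethyl[(2-methylbut-3-yn-1-yl)oxy]silane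
Conditions: dimethyl (1-diazo-2-oxopropyl)phosphonate, K2CO3, MeOH, 0 to 23 °C
Reagents that add atoms: dimethyl (1-diazo-2-oxopropyl)phosphonate, COP(=O)(OC)C(=[N+]=[N-])C(C)=O
Why: Ohira–Bestmann (Seyferth–Gilbert) homologation gives the terminal alkyne, and at 0 °C the α-stereocentre should be retained (the descriptor changes only by priority).

Step 17
Reactants: 24 terminal alkyne
Product: 25 (S)-tert-butyldimethyl{[2-methyl-4-(triisopropylsilyl)but-3-yn-1-yl]oxy}silane
Conditions: n-BuLi, THF, –78 °C; TIPSOTf, –78 to 0 °C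
Reagents that add atoms: triisopropylsilyl trifluoromethanesulfonate, CC(C)[Si](OS(=O)(=O)C(F)(F)F)(C(C)C)C(C)C
Why: C-silylation of the lithium acetylide masks the acidic alkyne C–H for the later organolithium step.

Step 18
Reactants: 25 bis-silyl compound
Product: 26 (S)-2-methyl-4-(triisopropylsilyl)but-3-yn-1-ol
Conditions: camphorsulfonic acid (cat.), MeOH, 0 °C
Reagents that add atoms: none
Why: Acid-catalysed methanolysis removes the primary O-silyl group, while the Si–C(sp) bond is stable to acid.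

Step 19
Reactants: 26 primary alcohol
Product: 27 (S)-(4-iodo-3-methylbut-1-yn-1-yl)triisopropylsilane
Conditions: [I][I], PPh3, imidazole, CH2Cl2, 0 to 23 °C
Reagents that add atoms: iodine, [I][I]
Why: Appel-type iodination of a primary alcohol takes place at CH2 and leaves the adjacent stereocentre untouched.

Step 20
Reactants: 20 silylated lactone, 27 (S)-iodide
Product: 29 ring A hemiketal: 20 with C6 converted into C(OH)–CH2–CH(CH3)–C≡C–Si(i-Pr)3 (side-chain carbon S), via alkyllithium 28 (not isolated)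
Conditions: 27, t-BuLi (2 equiv), Et2O/pentane, –78 °C; then 20, –78 °C; NH4Cl
Reagents that add atoms: none
Why: Iodine–lithium exchange followed by 1,2-addition to the lactone carbonyl; the tetrahedral lithium alkoxide is stable at –78 °C, so the addition should stop at the hemiketal.

Step 21
Reactants: 29 hemiketal
Product: 30 ring A tetrahydropyran: C2 CH2–(ring B unit of 9), C3 CH3 and C6 CH2–CH(CH3)–C≡C–Si(i-Pr)3 all equatorial (2,6-cis; 2,3-trans), C5 bearing equatorial OSiEt3 and axial CH3
Conditions: Et3SiH, BF3·OEt2, CH2Cl2, –78 to –40 °C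
Reagents that add atoms: none
Why: Kishi-type ionic reduction, in which BF3 ionises the hemiketal to the ring oxocarbenium ion and Et3SiH attacks axially, anti to the axial C5 methyl, so the C6 arm should end equatorial and cis to the C2 arm.

Step 22
Reactants: 30 bis-tetrahydropyran
Product: 31 diol: 30 with the C5 hydroxyl free and the ring B arm as (S)-CH(CH3)CH2OH; the alkyne silyl group is kept
Conditions: HF·pyridine, pyridine, THF, 0 to 23 °C
Reagents that add atoms: none
Why: Buffered HF cleaves the two Si–O bonds (primary TBDPS, tertiary TES), whereas the Si–C(sp) bond of the silyl alkyne should persist.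

Step 23
Reactants: 31 diol
Product: 32 aldehyde: ring B arm (S)-CH(CH3)CHO
Conditions: Dess–Martin periodinane, NaHCO3, CH2Cl2, 0 °C
Reagents that add atoms: none
Why: Dess–Martin oxidation of the primary alcohol; the tertiary alcohol cannot be oxidised and buffering should protect the α-stereocentre.

Step 24
Reactants: 32 aldehyde
Product: 33 (E)-enal: ring B arm CH(CH3)–CH=C(CH3)–CHO
Conditions: Ph3P=C(CH3)CHO, toluene, 80 °C
Reagents that add atoms: 2-(triphenylphosphoranylidene)propanal, CC(C=O)=P(c1ccccc1)(c1ccccc1)c1ccccc1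
Why: Wittig olefination with a stabilised ylide should give the (E)-trisubstituted enal.

Step 25
Reactants: 33 (E)-enal
Product: 34 (1E,3E)-dienyl iodide: ring B arm CH(CH3)–CH=C(CH3)–CH=CH–I
Conditions: CrCl2, CHI3, THF, 0 to 23 °C
Reagents that add atoms: iodoform, IC(I)I
Why: Takai iodo-olefination through a geminal dichromium species should give the (E)-alkenyl iodide.

Step 26
Reactants: 34 dienyl iodide
Product: 35 (E,E,E)-triene: ring B arm CH(CH3)–CH=C(CH3)–CH=CH–CH=CH–CH3, alkyne still silylated
Conditions: (E)-prop-1-enylboronic acid, Pd(PPh3)4 (cat.), TlOEt, THF/H2O, 23 °C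
Reagents that add atoms: (E)-prop-1-en-1-ylboronic acid, C/C=C/B(O)O
Why: Suzuki–Miyaura coupling proceeds with retention of both alkene geometries, and the silyl group keeps the alkyne out of the palladium chemistry.

Step 27
Reactants: 35 silyl alkyne
Product: 36 terminal alkyne: C6 arm of ring A CH2–CH(CH3)–C≡CH
Conditions: Bu4NF, THF, 0 to 23 °C
Reagents that add atoms: none
Why: Fluoride-induced cleavage of the alkynyl–silicon bond, to which the triene and the free tertiary alcohol are inert.

Step 28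
Reactants: 36 terminal alkyne
Product: 38 (E)-alkenyl iodide: C6 arm of ring A CH2–CH(CH3)–CH=CH–I, via alkenylzirconocene 37 (not isolated)
Conditions: Cp2Zr(H)Cl (excess), THF, 0 to 23 °C; then [I][I], –78 °C
Reagents that add atoms: iodine, [I][I]
Why: Syn-hydrozirconation places zirconium at the alkyne terminus and iodinolysis occurs with retention to give the (E)-iodide; the terminal alkyne should react much faster than the internal conjugated alkenes, and the hydroxyl only consumes one equivalent as its zirconium alkoxide.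

Step 29
Reactants: 39 ethyl (S)-4-chloro-3-hydroxybutanoate
Product: 40 ethyl (S)-4-azido-3-hydroxybutanoate
Conditions: NaN3, DMF, 90 °C
Reagents that add atoms: sodium azide, [Na+].[N-]=[N+]=[N-]
Why: SN2 displacement of the primary chloride by azide leaves the carbinol centre unchanged.

Step 30
Reactants: 40 azido alcohol
Product: 41 ethyl (S)-4-azido-3-(tert-butyldimethylsilyloxy)butanoate
Conditions: TBSCl, imidazole, DMF, 23 °C
Reagents that add atoms: tert-butyl(chloro)dimethylsilane, CC(C)(C)[Si](C)(C)Cl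
Why: Silyl protection of the secondary alcohol prevents retro-aldol and self-condensation at the aldehyde stage.

Step 31
Reactants: 41 silylated azido ester
Product: 42 (S)-4-azido-3-(tert-butyldimethylsilyloxy)butanal
Conditions: i-Bu2AlH, CH2Cl2, –78 °C; aqueous potassium sodium tartrate
Reagents that add atoms: none
Why: Low-temperature partial reduction of the ester, at which the azide should survive.

Step 32
Reactants: 42 β-silyloxy aldehyde
Product: 43 (2S,4R)-1-azido-2-(tert-butyldimethylsilyloxy)hept-6-en-4-ol (1,3-anti)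
Conditions: (+)-Ipc2B(allyl), Et2O, –78 °C; then NaOH, H2O2
Reagents that add atoms: (+)-B-allyldiisopinocampheylborane, C=CCB([C@H]1C[C@H]2C[C@H](C2(C)C)[C@@H]1C)[C@H]1C[C@H]2C[C@H](C2(C)C)[C@@H]1C
Why: Brown allylboration under reagent control should add allyl to the Re face and give the R carbinol, anti to the silyloxy centre.

Step 33
Reactants: 43 homoallylic alcohol
Product: 45 (4R,6S)-7-azido-6-(tert-butyldimethylsilyloxy)hept-1-en-4-yl carbamate, via N-trichloroacetyl carbamate 44 (not isolated)
Conditions: Cl3CC(O)NCO, CH2Cl2, 0 °C; then K2CO3, MeOH, 23 °C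
Reagents that add atoms: trichloroacetyl isocyanate, O=C=NC(=O)C(Cl)(Cl)Cl
Why: Kočovský carbamoylation: the alcohol adds to the isocyanate and methanolysis removes the trichloroacetyl group, with retention at the carbinol carbon.

Step 34
Reactants: 45 silyl carbamate
Product: 46 (4R,6S)-7-azido-6-hydroxyhept-1-en-4-yl carbamate
Conditions: aqueous HF, MeCN, 0 to 23 °C
Reagents that add atoms: none
Why: Acidic fluoride desilylation, under which carbamate, azide and alkene are stable and acyl migration is not promoted.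

Step 35
Reactants: 46 homoallylic carbamate
Product: 47 (2Z,5R,7S)-8-azido-7-hydroxy-2-(4,4,5,5-tetramethyl-1,3,2-dioxaborolan-2-yl)oct-2-en-5-yl carbamate (boron trans to the carbon chain)
Conditions: isopropenylboronic acid pinacol ester (excess), second-generation Grubbs catalyst (cat.), CH2Cl2, 40 °C
Reagents that add atoms: 2-isopropenyl-4,4,5,5-tetramethyl-1,3,2-dioxaborolane, C=C(C)B1OC(C)(C)C(C)(C)O1
Why: Olefin cross-metathesis of a terminal alkene with the 1,1-disubstituted alkenylboronate should give the trisubstituted alkenylboronate with the bulky boryl group trans to the chain.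

Step 36
Reactants: 48 methyl 2-methoxyacrylate
Product: 49 lithium 2-methoxyacrylate
Conditions: LiOH·H2O, THF/H2O, 0 to 23 °C; lyophilisation
Reagents that add atoms: lithium hydroxide, [Li+].[OH-]
Why: Saponification, with isolation as the lithium salt so that the acid-labile enol ether never meets acid.

Step 37
Reactants: 47 azido alkenylboronate, 49 lithium 2-methoxyacrylate
Product: 51 (2Z,5R,7S)-7-hydroxy-8-(2-methoxyacrylamido)-2-(4,4,5,5-tetramethyl-1,3,2-dioxaborolan-2-yl)oct-2-en-5-yl carbamate, via primary amine 50 (not isolated)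
Conditions: PMe3, THF/H2O, 23 °C; then 49, EDC·HCl, HOBt, DMF, 0 to 23 °C
Reagents that add atoms: none
Why: Staudinger reduction followed by carbodiimide amidation, in which the primary amine should be acylated in preference to the secondary hydroxyl and the carbamate nitrogen.

Step 38
Reactants: 38 (E)-alkenyl iodide, 51 alkenylboronate amide
Product: 52 CNP0155183.1
Conditions: Pd(PPh3)4 (cat.), TlOEt, degassed THF/H2O, 23 °C, dark
Reagents that add atoms: none
Why: Suzuki–Miyaura coupling with retention at both alkenyl partners should give the (E,E)-diene, and the TlOEt-accelerated room-temperature conditions should spare the free hydroxyls, the carbamate, the enol ether amide and the triene.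

## Compound list

1 | methyl (S)-3-hydroxy-2-methylpropanoate | COC(=O)[C@@H](C)CO | starting material
2 | methyl (S)-3-(tert-butyldiphenylsilyloxy)-2-methylpropanoate | COC(=O)[C@@H](C)CO[Si](c1ccccc1)(c1ccccc1)C(C)(C)C | intermediate
3 | (S)-3-(tert-butyldiphenylsilyloxy)-2-methylpropanal | O=C[C@@H](C)CO[Si](c1ccccc1)(c1ccccc1)C(C)(C)C | intermediate
4 | (2S,3R)-1-(tert-butyldiphenylsilyloxy)-2-methylhex-5-en-3-ol | C=CC[C@@H](O)[C@@H](C)CO[Si](c1ccccc1)(c1ccccc1)C(C)(C)C | intermediate
5 | 3-(benzyloxy)propanal | O=CCCOCc1ccccc1 | starting material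
6 | ring B trifluoroacetate (O-trifluoroacetyl ester of 7) | C(c1ccccc1)OCC[C@@H]1C[C@H](OC(=O)C(F)(F)F)C[C@H]([C@@H](C)CO[Si](c2ccccc2)(c2ccccc2)C(C)(C)C)O1 | intermediate
7 | (2R,4S,6R)-2-[2-(benzyloxy)ethyl]-6-[(S)-1-(tert-butyldiphenylsilyloxy)propan-2-yl]tetrahydro-2H-pyran-4-ol | C(c1ccccc1)OCC[C@@H]1C[C@H](O)C[C@H]([C@@H](C)CO[Si](c2ccccc2)(c2ccccc2)C(C)(C)C)O1 | intermediate
8 | (2R,4S,6R)-2-[2-(benzyloxy)ethyl]-4-methoxy-6-[(S)-1-(tert-butyldiphenylsilyloxy)propan-2-yl]tetrahydro-2H-pyran | C(c1ccccc1)OCC[C@@H]1C[C@H](OC)C[C@H]([C@@H](C)CO[Si](c2ccccc2)(c2ccccc2)C(C)(C)C)O1 | intermediate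
9 | 2-{(2R,4S,6R)-4-methoxy-6-[(S)-1-(tert-butyldiphenylsilyloxy)propan-2-yl]tetrahydro-2H-pyran-2-yl}ethan-1-ol | OCC[C@@H]1C[C@H](OC)C[C@H]([C@@H](C)CO[Si](c2ccccc2)(c2ccccc2)C(C)(C)C)O1 | intermediate
10 | 2-(ring B unit of 9)acetaldehyde | O=CC[C@@H]1C[C@H](OC)C[C@H]([C@@H](C)CO[Si](c2ccccc2)(c2ccccc2)C(C)(C)C)O1 | intermediate
11 | (2R,3S)-3-methyl-1-(ring B unit of 9)pent-4-en-2-ol (anti) | O[C@H](C[C@@H]1C[C@H](OC)C[C@H]([C@@H](C)CO[Si](c2ccccc2)(c2ccccc2)C(C)(C)C)O1)[C@@H](C)C=C | intermediate
12 | (2S,3R)-2-methyl-4-(ring B unit of 9)butane-1,3-diol (anti) | O[C@H](C[C@@H]1C[C@H](OC)C[C@H]([C@@H](C)CO[Si](c2ccccc2)(c2ccccc2)C(C)(C)C)O1)[C@@H](C)CO | intermediate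
13 | primary mono-p-toluenesulfonate of 12 | O[C@H](C[C@@H]1C[C@H](OC)C[C@H]([C@@H](C)CO[Si](c2ccccc2)(c2ccccc2)C(C)(C)C)O1)[C@@H](C)COS(=O)(=O)c1ccc(C)cc1 | intermediate
14 | (2R,3S)-3-methyl-2-[(ring B unit of 9)methyl]oxetane (trans) | O1[C@H](C[C@@H]2C[C@H](OC)C[C@H]([C@@H](C)CO[Si](c3ccccc3)(c3ccccc3)C(C)(C)C)O2)[C@@H](C)C1 | intermediate
15 | (S)-lactic acid | C[C@H](O)C(=O)O | starting material
16 | (2S,5S)-2-tert-butyl-5-methyl-1,3-dioxolan-4-one | C[C@@H]1O[C@H](C(C)(C)C)OC1=O | intermediate
17 | lithium enolate of 16 | [Li+].CC1=C([O-])O[C@@H](C(C)(C)C)O1 | intermediate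
18 | (2S,5R)-2-tert-butyl-5-methyl-1,3-dioxolan-4-one carrying at C5, trans to tert-butyl, the 3-hydroxy-2-methyl-4-(ring B unit of 9)butyl chain of opened 14 (alkoxide complexed to boron in the flask) | O[C@H](C[C@@H]1C[C@H](OC)C[C@H]([C@@H](C)CO[Si](c2ccccc2)(c2ccccc2)C(C)(C)C)O1)[C@@H](C)C[C@@]1(C)O[C@H](C(C)(C)C)OC1=O | intermediate
19 | (3R,5S,6R)-3-hydroxy-3,5-dimethyl-6-[(ring B unit of 9)methyl]tetrahydro-2H-pyran-2-one | O=C1O[C@H](C[C@@H]2C[C@H](OC)C[C@H]([C@@H](C)CO[Si](c3ccccc3)(c3ccccc3)C(C)(C)C)O2)[C@@H](C)C[C@@]1(C)O | intermediate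
20 | 3-O-triethylsilyl ether of 19 | O=C1O[C@H](C[C@@H]2C[C@H](OC)C[C@H]([C@@H](C)CO[Si](c3ccccc3)(c3ccccc3)C(C)(C)C)O2)[C@@H](C)C[C@@]1(C)O[Si](CC)(CC)CC | intermediate
21 | methyl (R)-3-hydroxy-2-methylpropanoate | COC(=O)[C@H](C)CO | starting material
22 | methyl (R)-3-(tert-butyldimethylsilyloxy)-2-methylpropanoate | COC(=O)[C@H](C)CO[Si](C)(C)C(C)(C)C | intermediate
23 | (R)-3-(tert-butyldimethylsilyloxy)-2-methylpropanal | O=C[C@H](C)CO[Si](C)(C)C(C)(C)C | intermediate
24 | (S)-tert-butyldimethyl[(2-methylbut-3-yn-1-yl)oxy]silane | C#C[C@H](C)CO[Si](C)(C)C(C)(C)C | intermediate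
25 | (S)-tert-butyldimethyl{[2-methyl-4-(triisopropylsilyl)but-3-yn-1-yl]oxy}silane | CC(C)[Si](C(C)C)(C(C)C)C#C[C@H](C)CO[Si](C)(C)C(C)(C)C | intermediate
26 | (S)-2-methyl-4-(triisopropylsilyl)but-3-yn-1-ol | CC(C)[Si](C(C)C)(C(C)C)C#C[C@H](C)CO | intermediate
27 | (S)-(4-iodo-3-methylbut-1-yn-1-yl)triisopropylsilane | CC(C)[Si](C(C)C)(C(C)C)C#C[C@H](C)CI | intermediate
28 | (R)-[2-methyl-4-(triisopropylsilyl)but-3-yn-1-yl]lithium | [Li]C[C@@H](C)C#C[Si](C(C)C)(C(C)C)C(C)C | intermediate
29 | ring A hemiketal (anomeric mixture), C6 bearing OH and the (S)-2-methyl-4-(triisopropylsilyl)but-3-ynyl chain | CC(C)[Si](C(C)C)(C(C)C)C#C[C@H](C)CC1(O)O[C@H](C[C@@H]2C[C@H](OC)C[C@H]([C@@H](C)CO[Si](c3ccccc3)(c3ccccc3)C(C)(C)C)O2)[C@@H](C)C[C@@]1(C)O[Si](CC)(CC)CC | intermediate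
30 | ring A/ring B bis-tetrahydropyran, 2,6-cis ring A, C5 OSiEt3, silyl alkyne, TBDPS ether | CC(C)[Si](C(C)C)(C(C)C)C#C[C@H](C)C[C@@H]1O[C@H](C[C@@H]2C[C@H](OC)C[C@H]([C@@H](C)CO[Si](c3ccccc3)(c3ccccc3)C(C)(C)C)O2)[C@@H](C)C[C@@]1(C)O[Si](CC)(CC)CC | intermediate
31 | diol (tertiary C5 hydroxyl of ring A; primary hydroxyl on the ring B arm), silyl alkyne | CC(C)[Si](C(C)C)(C(C)C)C#C[C@H](C)C[C@@H]1O[C@H](C[C@@H]2C[C@H](OC)C[C@H]([C@@H](C)CO)O2)[C@@H](C)C[C@@]1(C)O | intermediate
32 | aldehyde on the ring B arm | CC(C)[Si](C(C)C)(C(C)C)C#C[C@H](C)C[C@@H]1O[C@H](C[C@@H]2C[C@H](OC)C[C@H]([C@@H](C)C=O)O2)[C@@H](C)C[C@@]1(C)O | intermediate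
33 | (E)-2-methyl enal on the ring B arm | CC(C)[Si](C(C)C)(C(C)C)C#C[C@H](C)C[C@@H]1O[C@H](C[C@@H]2C[C@H](OC)C[C@H]([C@@H](C)/C=C(C)/C=O)O2)[C@@H](C)C[C@@]1(C)O | intermediate
34 | (1E,3E)-dienyl iodide on the ring B arm | CC(C)[Si](C(C)C)(C(C)C)C#C[C@H](C)C[C@@H]1O[C@H](C[C@@H]2C[C@H](OC)C[C@H]([C@@H](C)/C=C(C)/C=C/I)O2)[C@@H](C)C[C@@]1(C)O | intermediate
35 | (E,E,E)-triene, silyl alkyne | CC(C)[Si](C(C)C)(C(C)C)C#C[C@H](C)C[C@@H]1O[C@H](C[C@@H]2C[C@H](OC)C[C@H]([C@@H](C)/C=C(C)/C=C/C=C/C)O2)[C@@H](C)C[C@@]1(C)O | intermediate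
36 | (E,E,E)-triene, terminal alkyne | C#C[C@H](C)C[C@@H]1O[C@H](C[C@@H]2C[C@H](OC)C[C@H]([C@@H](C)/C=C(C)/C=C/C=C/C)O2)[C@@H](C)C[C@@]1(C)O | intermediate
37 | (E)-alkenylzirconocene chloride from 36 (tertiary oxygen as its chlorozirconocene alkoxide; cyclopentadienyl rings drawn σ-bonded) | Cl[Zr](C1C=CC=C1)(C1C=CC=C1)/C=C/[C@H](C)C[C@@H]1O[C@H](C[C@@H]2C[C@H](OC)C[C@H]([C@@H](C)/C=C(C)/C=C/C=C/C)O2)[C@@H](C)C[C@@]1(C)O[Zr](Cl)(C1C=CC=C1)C1C=CC=C1 | intermediate
38 | (E)-alkenyl iodide with rings A and B and the triene | I/C=C/[C@H](C)C[C@@H]1O[C@H](C[C@@H]2C[C@H](OC)C[C@H]([C@@H](C)/C=C(C)/C=C/C=C/C)O2)[C@@H](C)C[C@@]1(C)O | intermediate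
39 | ethyl (S)-4-chloro-3-hydroxybutanoate | CCOC(=O)C[C@H](O)CCl | starting material
40 | ethyl (S)-4-azido-3-hydroxybutanoate | CCOC(=O)C[C@H](O)CN=[N+]=[N-] | intermediate
41 | ethyl (S)-4-azido-3-(tert-butyldimethylsilyloxy)butanoate | CCOC(=O)C[C@H](O[Si](C)(C)C(C)(C)C)CN=[N+]=[N-] | intermediate
42 | (S)-4-azido-3-(tert-butyldimethylsilyloxy)butanal | O=CC[C@H](O[Si](C)(C)C(C)(C)C)CN=[N+]=[N-] | intermediate
43 | (2S,4R)-1-azido-2-(tert-butyldimethylsilyloxy)hept-6-en-4-ol | C=CC[C@@H](O)C[C@H](O[Si](C)(C)C(C)(C)C)CN=[N+]=[N-] | intermediate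
44 | N-trichloroacetyl carbamate of 43 | C=CC[C@@H](OC(=O)NC(=O)C(Cl)(Cl)Cl)C[C@H](O[Si](C)(C)C(C)(C)C)CN=[N+]=[N-] | intermediate
45 | (4R,6S)-7-azido-6-(tert-butyldimethylsilyloxy)hept-1-en-4-yl carbamate | C=CC[C@@H](OC(N)=O)C[C@H](O[Si](C)(C)C(C)(C)C)CN=[N+]=[N-] | intermediate
46 | (4R,6S)-7-azido-6-hydroxyhept-1-en-4-yl carbamate | C=CC[C@@H](OC(N)=O)C[C@H](O)CN=[N+]=[N-] | intermediate
47 | (2Z,5R,7S)-8-azido-7-hydroxy-2-(4,4,5,5-tetramethyl-1,3,2-dioxaborolan-2-yl)oct-2-en-5-yl carbamate | [N-]=[N+]=NC[C@@H](O)C[C@@H](C/C=C(C)/B1OC(C)(C)C(C)(C)O1)OC(N)=O | intermediate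
48 | methyl 2-methoxyacrylate | C=C(OC)C(=O)OC | starting material
49 | lithium 2-methoxyacrylate | [Li+].C=C(OC)C([O-])=O | intermediate
50 | (2Z,5R,7S)-8-amino-7-hydroxy-2-(4,4,5,5-tetramethyl-1,3,2-dioxaborolan-2-yl)oct-2-en-5-yl carbamate | NC[C@@H](O)C[C@@H](C/C=C(C)/B1OC(C)(C)C(C)(C)O1)OC(N)=O | intermediate
51 | (2Z,5R,7S)-7-hydroxy-8-(2-methoxyacrylamido)-2-(4,4,5,5-tetramethyl-1,3,2-dioxaborolan-2-yl)oct-2-en-5-yl carbamate | C=C(OC)C(=O)NC[C@@H](O)C[C@@H](C/C=C(C)/B1OC(C)(C)C(C)(C)O1)OC(N)=O | intermediate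
52 | CNP0155183.1 | C=C(OC)C(=O)NC[C@@H](O)C[C@@H](C/C=C(C)/C=C/[C@H](C)C[C@@H]1O[C@H](C[C@@H]2C[C@H](OC)C[C@H]([C@@H](C)/C=C(C)/C=C/C=C/C)O2)[C@@H](C)C[C@@]1(C)O)OC(N)=O | target

## Step count and risks

Total step count: 38.
Longest linear sequence: 22 steps (steps 1–10, 12, 13, 20–28 and 38).

Steps most likely to fail:

1. Step 12 (proposed new method). The enolate may decompose before it opens the β-branched oxetane, O-alkylation may compete, or the acyl transfer that closes ring A may stall. The fallback makes the two bonds in separate known operations, setting out from diol 12. Selective iodination of the primary hydroxyl (iodine, PPh3, imidazole) should give the iodohydrin F1. Silylation of the secondary hydroxyl (TESCl, imidazole) should give the iodo silyl ether F2. Alkylation of enolate 17 (from 16, LiN(i-Pr)2, THF/DMPU, –78 to –30 °C) with F2, anti to tert-butyl, should give the C-alkylated dioxolanone F3. Camphorsulfonic acid in MeOH/CH2Cl2 then removes the TES group and lactonises with loss of pivalaldehyde, and the route is rejoined at lactone 19.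

2. Step 28. Chemoselectivity may be lost through hydrozirconation of the conjugated triene, and the triene may isomerise during iodinolysis of the zirconium species. The fallback sets out from alkyne 36. Palladium-catalysed syn-hydrostannation (Bu3SnH, PdCl2(PPh3)2 cat., THF, 0 °C) should give the (E)-alkenylstannane F4. Iododestannylation by titration with iodine in CH2Cl2 at –78 °C then rejoins the route at alkenyl iodide 38.

3. Step 25. The E selectivity of the iodo-olefination may erode on a conjugated aldehyde, and the light-sensitive dienyl iodide may decompose before coupling. The fallback sets out from enal 33. A Horner–Wadsworth–Emmons reaction with the lithium anion of diethyl (E)-but-2-enylphosphonate (LiN(SiMe3)2, THF, –78 to 0 °C, in excess to cover the free hydroxyl) should give the triene directly. The route is rejoined at 35, by-passing 34 and step 26; no new compound is made (F0).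

Further compounds
F1 | step 12 | primary iodide of diol 12 with the secondary hydroxyl free: 4-iodo-3-methyl-1-(ring B unit of 9)butan-2-ol, anti | O[C@H](C[C@@H]1C[C@H](OC)C[C@H]([C@@H](C)CO[Si](c2ccccc2)(c2ccccc2)C(C)(C)C)O1)[C@@H](C)CI
F2 | step 12 | triethylsilyl ether of F1 | CC[Si](CC)(CC)O[C@H](C[C@@H]1C[C@H](OC)C[C@H]([C@@H](C)CO[Si](c2ccccc2)(c2ccccc2)C(C)(C)C)O1)[C@@H](C)CI
F3 | step 12 | C5-alkylated (2S,5R)-dioxolanone, the triethylsilyl ether of 18 | CC[Si](CC)(CC)O[C@H](C[C@@H]1C[C@H](OC)C[C@H]([C@@H](C)CO[Si](c2ccccc2)(c2ccccc2)C(C)(C)C)O1)[C@@H](C)C[C@@]1(C)O[C@H](C(C)(C)C)OC1=O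
F4 | step 28 | (E)-alkenyl tributylstannane from 36 | CCCC[Sn](CCCC)(CCCC)/C=C/[C@H](C)C[C@@H]1O[C@H](C[C@@H]2C[C@H](OC)C[C@H]([C@@H](C)/C=C(C)/C=C/C=C/C)O2)[C@@H](C)C[C@@]1(C)O
F0 | step 25 | none | none
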